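(Readings and results are simulated with constants of no real substance, and the scatter is random.)

56.4% of the starting material charged to the theta run was still unreacted at 6.1 h, and the meeting opened on that figure. These flasks and readings were before it:

| flask | starting material | free catalyst | product | time |
|---|---|---|---|---|
| theta | 0.500 M | 0.0500 M |  |  |
| delta | 0.250 M | 0.0500 M |  |  |
| eta | 0.500 M | 0.0500 M | 0.150 M |  |
| zeta | 0.500 M | 0.0750 M |  |  |
| beta | 2.50 M | 0.0500 M |  | 6.1 h |

- theta run (time / h: [product] / M): 0.24: 0.0167; 0.55: 0.0335; 1.2: 0.0712; 2.7: 0.1335; 6.1: 0.2178
- delta run (time / h: [product] / M): 0.24: 0.0033; 0.55: 0.0122; 1.2: 0.0271; 2.7: 0.0602; 6.1: 0.1041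
- eta run (time / h: [product] / M): 0.24: 0.1644; 0.55: 0.1854; 1.2: 0.2123; 2.7: 0.2635; 6.1: 0.3381
- zeta run (time / h: [product] / M): 0.24: 0.0183; 0.55: 0.0437; 1.2: 0.0854; 2.7: 0.1524; 6.1: 0.2345

(each reading ± 0.002 M)

1. reaction order in [starting material] at the outset, round the charge of the theta run, defined at two percent of the starting material turned into product (one fixed amount of product, the same in the runs compared)
2. reaction order in [free catalyst] at the outset, round the charge of the theta run, defined at two percent of the starting material turned into product
3. the delta run starts with 0.250 M less of starting material than the theta run, and with no product. Compared where both hold the same amount of starting material, once fifteen percent of what the delta run was charged with has turned into product, is the delta run faster, slower or alike (within a tenth)?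
4. product in the beta run at 6.1 h, as a share of the starting material charged

- Overall: starting material -> product, with free catalyst as catalyst.
- Constant volume, constant temperature.
- A reading of a species includes what of it is bound.
- An order is taken over about fifteen percent of the charge, up and down.

The kineticist proposed comparing runs by the fraction left, not the fraction made: take the natural log of the charge over what remains, and divide by the time. For the theta run at 6.1 h this gives 0.0938 h⁻¹. The kineticist called this the fade, the share of what is left that goes per hour, averaged from the start; it is an apparent first-order rate constant.

The bench chemist objected that charge plainly matters early on. At 1.2 h the theta run's fade is 0.128 h⁻¹, while at 1.2 h the delta run's is 0.0956 h⁻¹, a ratio of 1.34. The kineticist replied that by 6.1 h the delta run reads 0.0883 h⁻¹, so the ratio has shrunk to 1.06.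

The chair asked what this meant for the beta run, which is sampled at that same time. The kineticist's own reckoning held the theta run's fade and took one minus the exponential of minus fade times time, which gives 43.6% of the charge as product.

The forecast was then entered: order 1.3 in [starting material], order 0.6 in [free catalyst], the delta run faster at equal starting material, and 36% for the beta run. That last figure is less than the kineticist's. The forecast's own integration gave about 44%, and it came down from that on the ground that “this extrapolation is fivefold, so I expect less”.

The simulation gives orders of 1.4 and 0.47, the delta run faster, and 45.9% of the charge as product in the beta run.

    free catalyst + starting material ⇌ catalyst-substrate complex, settled at all times (0.5760 M⁻¹)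
    catalyst-substrate complex + starting material ⇌ doubly bound catalyst, settled at all times (0.3930 M⁻¹)
    doubly bound catalyst → product + catalyst-substrate complex (16.74 h⁻¹)
    free catalyst + product → spent catalyst + product (4.140 M⁻¹ h⁻¹)
    starting material → product (0.06588 h⁻¹)

The fade of the beta run comes to 0.101 h⁻¹ against 0.0938 h⁻¹ for the theta run, on a charge 5.00 times as large. The path from starting material straight to product removes a fixed share of what is left each hour, 0.0659 h⁻¹, and without that path the beta run reaches 24.6%, not 45.9%. Carried to the eta run, counting product made beyond its charge of product, a fade of 0.0774 h⁻¹ puts half of the starting material turned at 8.96 h, and the eta run gets there at 9.15 h.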